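**Strategy.** The target is the C–O dehydrodimer of a single 2-ethyl-3-hydroxynaphthoquinone. The route therefore rests on closing that monomer's carbocycle between the carbonyl carbon that becomes trione C4 (flanked by the C3 oxygen) and arene carbon C4a, which sits ortho to the C8a–C1(=O) junction. A squarate-derived 4-aryl-4-hydroxycyclobutenone does this in one thermal operation: 4π ring opening to an aryl(vinyl)ketene, 6π closure of the ketene carbon onto the only free ortho carbon, and tautomerisation give the fully substituted naphthalene-1,4-diol, oxidised in the same flask to the quinone. A chiral λ3-iodane then joins two monomers and sets the lone quaternary stereocentre.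

Key step: step 5

PMB = 4-methoxybenzyl throughout.

Assumption: the step 7 reagent, C2-symmetric 2,6-bis[1-(mesitylcarbamoyl)ethoxy]-1-(diacetoxyiodo)benzene, CC(Oc1cccc(OC(C)C(=O)Nc2c(C)cc(C)cc2C)c1I(OC(C)=O)OC(C)=O)C(=O)Nc1c(C)cc(C)cc1C, is made beforehand from the corresponding iodoarene (taken to be commercially available) with peracetic acid in AcOH. The reagent enantiomer is chosen so that the (S)-dimer is formed.

**Step 1**
Reactants: 1 benzene-1,2,4-triol
Product: 2 1,2,4-tris[(4-methoxybenzyl)oxy]benzene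
Conditions: PMBCl (3.3 equiv), K2CO3, Bu4NI (cat.), degassed DMF, Ar, 0 to 50 °C
Reagents that add atoms: 4-methoxybenzyl chloride, COc1ccc(CCl)cc1
Why: Williamson etherification of the three phenols, with air excluded so that the triol is not oxidised to hydroxybenzoquinone.

**Step 2**
Reactants: 2 1,2,4-tris[(4-methoxybenzyl)oxy]benzene
Product: 3 1-bromo-2,4,5-tris[(4-methoxybenzyl)oxy]benzene
Conditions: NBS (1.0 equiv), MeCN, 0 °C, dark
Reagents that add atoms: N-bromosuccinimide, O=C1CCC(=O)N1Br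
Why: Electrophilic aromatic bromination should go to C5 of the central ring, which is para to one alkoxy group, ortho to another and far more activated than the anisyl rings.

**Step 3**
Reactants: 3 1-bromo-2,4,5-tris[(4-methoxybenzyl)oxy]benzene; 4 dimethyl squarate (3,4-dimethoxycyclobut-3-ene-1,2-dione)
Product: 7 racemic 2,3-dimethoxy-4-{2,4,5-tris[(4-methoxybenzyl)oxy]phenyl}-4-[(trimethylsilyl)oxy]cyclobut-2-en-1-one, via aryllithium 5 (not isolated), via lithium cyclobutenolate 6 (not isolated)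
Conditions: n-BuLi, THF, −78 °C; cannulate into 4, THF, −78 °C; TMSCl, −78 to 0 °C; aq. NaHCO3
Reagents that add atoms: chlorotrimethylsilane, C[Si](C)(C)Cl
Why: Bromine–lithium exchange, 1,2-addition of the aryllithium to one squarate carbonyl (inverse addition prevents double addition) and in-flask O-silylation of the tertiary alkoxide, so that the next organolithium meets no acidic proton.

**Step 4**
Reactants: 7 racemic 2,3-dimethoxy-4-aryl-4-[(trimethylsilyl)oxy]cyclobut-2-en-1-one
Product: 10 racemic 3-ethyl-4-hydroxy-2-methoxy-4-{2,4,5-tris[(4-methoxybenzyl)oxy]phenyl}cyclobut-2-en-1-one, via lithium alkoxide 8 (not isolated), via silyl ether 9 (not isolated)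
Conditions: EtLi, THF, −78 °C; TFAA, −78 °C, then aq. NaHCO3; crude, TBAF–AcOH (1:1), THF, 0 °C
Reagents that add atoms: ethyllithium, [Li]CC
Why: Stork–Danheiser-type alkylative 1,3-carbonyl transposition of the squarate vinylogous ester: EtLi adds 1,2 to the only carbonyl, trifluoroacetylation ionises the new tertiary alkoxide to a methoxy-stabilised cyclobutenyl cation that loses methyl trifluoroacetate to leave the carbonyl next to C–OMe, and buffered fluoride frees the carbinol.

**Step 5**
Reactants: 10 racemic 3-ethyl-4-hydroxy-2-methoxy-4-arylcyclobut-2-en-1-one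
Product: 13 2-ethyl-3-methoxy-5,6,8-tris[(4-methoxybenzyl)oxy]naphthalene-1,4-dione, via aryl(vinyl)ketene 11 (not isolated), via naphthohydroquinone 12 (not isolated)
Conditions: degassed p-xylene, 138 °C; then Ag2O, MgSO4, Et2O, rt
Reagents that add atoms: none
Why: Moore rearrangement: thermal conrotatory 4π ring opening cleaves the C1–C4 bond of the cyclobutenone with the hydroxyl rotating outward (donor torquoselectivity), so the aryl group ends up cis to the ketene in 11. The ketene carbon, whose neighbour is the methoxy-bearing carbon, then bonds to the aryl ortho carbon in a thermal 6π electrocyclisation (six-membered ring, hexatriene-to-cyclohexadiene mode) and enolisation gives diol 12; this is the known ring expansion of 4-aryl-4-hydroxycyclobutenones to 1,4-naphthohydroquinones. No stereocentre is formed, and the carbinol stereocentre of 10 is destroyed. Regiochemistry is the selectivity that matters: the other ortho position of the aryl group carries a PMB ether, so only the CH ortho carbon can close, and the transposed placement of C=O next to C–OMe in 10 fixes which carbonyl ends up beside the oxygen-bearing carbon. The three donor oxygens should make the arene nucleophilic enough for closure to outrun capture of the ketene by the enol hydroxyl. Ag2O then oxidises the air-sensitive diol to quinone 13 without touching the PMB ethers.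

**Step 6**
Reactants: 13 2-ethyl-3-methoxy-5,6,8-tris[(4-methoxybenzyl)oxy]naphthalene-1,4-dione
Product: 15 2-ethyl-3-hydroxy-5,6,8-tris[(4-methoxybenzyl)oxy]naphthalene-1,4-dione, via sodium quinonolate 14 (not isolated)
Conditions: 1 M NaOH, THF–H2O, Ar, 0 °C to rt; then 1 M HCl to pH 4, 0 °C
Reagents that add atoms: sodium hydroxide, [Na+].[OH-]
Why: Vinylogous ester saponification by addition–elimination: hydroxide adds to the methoxy-bearing quinone carbon and expels methoxide, the resulting hydroxyquinone anion is inert to further attack, and aryl PMB ethers tolerate base and the pH 4 work-up.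

**Step 7**
Reactants: 15 2-ethyl-3-hydroxy-5,6,8-tris[(4-methoxybenzyl)oxy]naphthalene-1,4-dione (two molecules)
Product: 17 (S)-2-ethyl-2-({3-ethyl-5,7,8-tris[(4-methoxybenzyl)oxy]-1,4-dioxo-1,4-dihydronaphthalen-2-yl}oxy)-5,6,8-tris[(4-methoxybenzyl)oxy]naphthalene-1,3,4(2H)-trione, via bis(quinonyloxy)iodane 16 (not isolated)
Conditions: lactamide aryl-I(OAc)2 (0.55 equiv, using the enantiomer that gives (S)-17), 4 Å MS, CH2Cl2, −40 to −20 °C, dark
Reagents that add atoms: none
Why: Proposed new method: exchange of both acetates by the vinylogous-acid hydroxyl gives iodane 16, in which one iodine-bound quinonyloxy oxygen attacks the ethyl-bearing enol carbon of the other in an SN2′-type reductive ligand coupling that expels the iodoarene and leaves the C3 carbonyl; the closest known reactions are chiral aryl-λ3-iodane spirolactonisations of naphthols and α-oxygenations of 1,3-dicarbonyls, together with the racemic C–O dehydrodimerisation of 3-alkyl-2-hydroxynaphthoquinones by one-electron oxidants; the (S)-centre is set by the reagent's hydrogen-bonded C2-symmetric lactamide pocket shielding one face of the bound enol, and C–O rather than C–C or O–O coupling is favoured by the fully substituted carbon and by delivery from iodine.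

**Step 8**
Reactants: 17 (S)-hexa-PMB dimer
Product: 18 (S)-2-ethyl-2-[(3-ethyl-5,7,8-trihydroxy-1,4-dioxo-1,4-dihydronaphthalen-2-yl)oxy]-5,6,8-trihydroxynaphthalene-1,3,4(2H)-trione (CNP0325426.1)
Conditions: TFA (10% v/v), pentamethylbenzene (20 equiv), CH2Cl2, 0 °C; cold evaporation; RP-HPLC (MeCN–H2O, 0.1% HCO2H)
Reagents that add atoms: none
Why: Acidolysis of the six aryl PMB ethers with Friedel–Crafts capture of the 4-methoxybenzyl cation by pentamethylbenzene, in a medium free of base and nucleophiles, so the vinylogous ester linkage should stay intact and the quaternary centre, which has no α-hydrogen, cannot epimerise.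

**Compound list**
1 | benzene-1,2,4-triol | Oc1ccc(O)c(O)c1 | starting material
2 | 1,2,4-tris[(4-methoxybenzyl)oxy]benzene | COc1ccc(COc2ccc(OCc3ccc(OC)cc3)c(OCc3ccc(OC)cc3)c2)cc1 | intermediate
3 | 1-bromo-2,4,5-tris[(4-methoxybenzyl)oxy]benzene | Brc1cc(OCc2ccc(OC)cc2)c(OCc2ccc(OC)cc2)cc1OCc1ccc(OC)cc1 | intermediate
4 | dimethyl squarate | COC1=C(OC)C(=O)C1=O | starting material
5 | {2,4,5-tris[(4-methoxybenzyl)oxy]phenyl}lithium | [Li]c1cc(OCc2ccc(OC)cc2)c(OCc2ccc(OC)cc2)cc1OCc1ccc(OC)cc1 | intermediate (not isolated)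
6 | lithium 2,3-dimethoxy-4-oxo-1-{2,4,5-tris[(4-methoxybenzyl)oxy]phenyl}cyclobut-2-en-1-olate (racemic) | COC1=C(OC)C(O[Li])(c2cc(OCc3ccc(OC)cc3)c(OCc3ccc(OC)cc3)cc2OCc2ccc(OC)cc2)C1=O | intermediate (not isolated)
7 | 2,3-dimethoxy-4-{2,4,5-tris[(4-methoxybenzyl)oxy]phenyl}-4-[(trimethylsilyl)oxy]cyclobut-2-en-1-one (racemic) | COC1=C(OC)C(O[Si](C)(C)C)(c2cc(OCc3ccc(OC)cc3)c(OCc3ccc(OC)cc3)cc2OCc2ccc(OC)cc2)C1=O | intermediate
8 | lithium 1-ethyl-2,3-dimethoxy-4-aryl-4-[(trimethylsilyl)oxy]cyclobut-2-en-1-olate (diastereomer mixture) | CCC1(O[Li])C(OC)=C(OC)C1(O[Si](C)(C)C)c1cc(OCc2ccc(OC)cc2)c(OCc2ccc(OC)cc2)cc1OCc1ccc(OC)cc1 | intermediate (not isolated)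
9 | 3-ethyl-2-methoxy-4-{2,4,5-tris[(4-methoxybenzyl)oxy]phenyl}-4-[(trimethylsilyl)oxy]cyclobut-2-en-1-one (racemic) | CCC1=C(OC)C(=O)C1(O[Si](C)(C)C)c1cc(OCc2ccc(OC)cc2)c(OCc2ccc(OC)cc2)cc1OCc1ccc(OC)cc1 | intermediate (not isolated)
10 | 3-ethyl-4-hydroxy-2-methoxy-4-{2,4,5-tris[(4-methoxybenzyl)oxy]phenyl}cyclobut-2-en-1-one (racemic) | CCC1=C(OC)C(=O)C1(O)c1cc(OCc2ccc(OC)cc2)c(OCc2ccc(OC)cc2)cc1OCc1ccc(OC)cc1 | intermediate
11 | 3-ethyl-4-hydroxy-2-methoxy-4-{2,4,5-tris[(4-methoxybenzyl)oxy]phenyl}buta-1,3-dien-1-one (aryl cis to the ketene carbon) | O=C=C(OC)/C(CC)=C(/O)c1cc(OCc2ccc(OC)cc2)c(OCc2ccc(OC)cc2)cc1OCc1ccc(OC)cc1 | intermediate (not isolated)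
12 | 2-ethyl-3-methoxy-5,6,8-tris[(4-methoxybenzyl)oxy]naphthalene-1,4-diol | CCc1c(OC)c(O)c2c(OCc3ccc(OC)cc3)c(OCc3ccc(OC)cc3)cc(OCc3ccc(OC)cc3)c2c1O | intermediate (not isolated)
13 | 2-ethyl-3-methoxy-5,6,8-tris[(4-methoxybenzyl)oxy]naphthalene-1,4-dione | CCC1=C(OC)C(=O)c2c(OCc3ccc(OC)cc3)c(OCc3ccc(OC)cc3)cc(OCc3ccc(OC)cc3)c2C1=O | intermediate
14 | sodium 3-ethyl-5,7,8-tris[(4-methoxybenzyl)oxy]-1,4-dioxo-1,4-dihydronaphthalen-2-olate | CCC1=C([O-])C(=O)c2c(OCc3ccc(OC)cc3)c(OCc3ccc(OC)cc3)cc(OCc3ccc(OC)cc3)c2C1=O.[Na+] | intermediate (not isolated)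
15 | 2-ethyl-3-hydroxy-5,6,8-tris[(4-methoxybenzyl)oxy]naphthalene-1,4-dione | CCC1=C(O)C(=O)c2c(OCc3ccc(OC)cc3)c(OCc3ccc(OC)cc3)cc(OCc3ccc(OC)cc3)c2C1=O | intermediate
16 | 2,6-bis[1-(mesitylcarbamoyl)ethoxy]phenyl-bis(quinonyloxy)-λ3-iodane, both acetates replaced by the oxygen of 15 (one enantiomer; the SMILES of 16 and of the step 7 reagent omit the configuration of the lactamide stereocentres) | CC(Oc1cccc(OC(C)C(=O)Nc2c(C)cc(C)cc2C)c1I(OC1=C(CC)C(=O)c2c(OCc3ccc(OC)cc3)cc(OCc3ccc(OC)cc3)c(OCc3ccc(OC)cc3)c2C1=O)OC1=C(CC)C(=O)c2c(OCc3ccc(OC)cc3)cc(OCc3ccc(OC)cc3)c(OCc3ccc(OC)cc3)c2C1=O)C(=O)Nc1c(C)cc(C)cc1C | intermediate (not isolated)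
17 | (S)-2-ethyl-2-({3-ethyl-5,7,8-tris[(4-methoxybenzyl)oxy]-1,4-dioxo-1,4-dihydronaphthalen-2-yl}oxy)-5,6,8-tris[(4-methoxybenzyl)oxy]naphthalene-1,3,4(2H)-trione | CCC1=C(O[C@]2(CC)C(=O)C(=O)c3c(OCc4ccc(OC)cc4)c(OCc4ccc(OC)cc4)cc(OCc4ccc(OC)cc4)c3C2=O)C(=O)c2c(OCc4ccc(OC)cc4)c(OCc4ccc(OC)cc4)cc(OCc4ccc(OC)cc4)c2C1=O | intermediate
18 | (S)-2-ethyl-2-[(3-ethyl-5,7,8-trihydroxy-1,4-dioxo-1,4-dihydronaphthalen-2-yl)oxy]-5,6,8-trihydroxynaphthalene-1,3,4(2H)-trione | CCC1=C(O[C@]2(CC)C(=O)C(=O)c3c(O)c(O)cc(O)c3C2=O)C(=O)c2c(O)c(O)cc(O)c2C1=O | target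

**Totals and risks**
Total step count: 8. Longest linear sequence: 8 steps (from 1; dimethyl squarate 4 enters in step 3).

Steps most likely to fail:

1. Step 7 (proposed new method). The coupling may proceed with poor facial selectivity if C–O bond formation escapes the iodine coordination sphere through a radical pair, and acetate or adventitious water may capture the activated enol instead of the second quinone. Fallback, from 15 back to 17: lead dioxide in AcOH–CH2Cl2 at rt, the known one-electron dehydrodimerisation of 3-alkyl-2-hydroxy-1,4-naphthoquinones, should give the racemic hexa-PMB dimer F1. Preparative HPLC on an immobilised amylose carbamate phase with a non-nucleophilic eluent would then separate the (S)-enantiomer, which is 17, from the (R)-hexa-PMB dimer F2, and the route continues with step 8.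

2. Step 5 (key step). The ketene may be intercepted by its own enol hydroxyl (lactonisation to a furanone) or protonated before the electrocyclisation, and PMB ethers may be lost on prolonged heating. Fallback, from 9 (kept by leaving out the fluoride treatment of step 4) back to 13: heating the silyl ether in p-xylene runs the same ring opening and closure with the oxygen masked and should give 3-ethyl-2-methoxy-5,7,8-tris[(4-methoxybenzyl)oxy]-4-[(trimethylsilyl)oxy]naphthalen-1-ol F3. A separate oxidative desilylation with PhI(OAc)2 in MeCN–H2O at 0 °C then gives quinone 13.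

3. Step 4. Ionisation may occur at the benzylic silyloxy carbon, which the very electron-rich aryl group stabilises, instead of at the ethyl carbinol, and the acylating medium may attack the PMB ethers. Fallback, from 4 and 5 back to 10 (cyclobutenedione monoketal tactic): EtLi and 4 in THF at −78 °C give 4-ethyl-4-hydroxy-2,3-dimethoxycyclobut-2-en-1-one F4. Methanol with catalytic BF3·OEt2 ionises its tertiary alcohol and traps the cation as the monoketal 2-ethyl-3,4,4-trimethoxycyclobut-2-en-1-one F5. Aryllithium 5 adds to the only carbonyl of F5 to give, after aqueous quench, 2-ethyl-3,4,4-trimethoxy-1-{2,4,5-tris[(4-methoxybenzyl)oxy]phenyl}cyclobut-2-en-1-ol F6. Mild ketal hydrolysis (wet silica–oxalic acid) then delivers 10.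

**Further compounds**
F1 | step 7 | racemic 2-ethyl-2-({3-ethyl-5,7,8-tris[(4-methoxybenzyl)oxy]-1,4-dioxo-1,4-dihydronaphthalen-2-yl}oxy)-5,6,8-tris[(4-methoxybenzyl)oxy]naphthalene-1,3,4(2H)-trione | CCC1=C(OC2(CC)C(=O)C(=O)c3c(OCc4ccc(OC)cc4)c(OCc4ccc(OC)cc4)cc(OCc4ccc(OC)cc4)c3C2=O)C(=O)c2c(OCc4ccc(OC)cc4)c(OCc4ccc(OC)cc4)cc(OCc4ccc(OC)cc4)c2C1=O
F2 | step 7 | (R)-enantiomer of 17 | CCC1=C(O[C@@]2(CC)C(=O)C(=O)c3c(OCc4ccc(OC)cc4)c(OCc4ccc(OC)cc4)cc(OCc4ccc(OC)cc4)c3C2=O)C(=O)c2c(OCc4ccc(OC)cc4)c(OCc4ccc(OC)cc4)cc(OCc4ccc(OC)cc4)c2C1=O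
F3 | step 5 | 3-ethyl-2-methoxy-5,7,8-tris[(4-methoxybenzyl)oxy]-4-[(trimethylsilyl)oxy]naphthalen-1-ol | CCc1c(OC)c(O)c2c(OCc3ccc(OC)cc3)c(OCc3ccc(OC)cc3)cc(OCc3ccc(OC)cc3)c2c1O[Si](C)(C)C
F4 | step 4 | 4-ethyl-4-hydroxy-2,3-dimethoxycyclobut-2-en-1-one (racemic) | CCC1(O)C(OC)=C(OC)C1=O
F5 | step 4 | 2-ethyl-3,4,4-trimethoxycyclobut-2-en-1-one | CCC1=C(OC)C(OC)(OC)C1=O
F6 | step 4 | 2-ethyl-3,4,4-trimethoxy-1-{2,4,5-tris[(4-methoxybenzyl)oxy]phenyl}cyclobut-2-en-1-ol (racemic) | CCC1=C(OC)C(OC)(OC)C1(O)c1cc(OCc2ccc(OC)cc2)c(OCc2ccc(OC)cc2)cc1OCc1ccc(OC)cc1
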